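4 questions stand on 3 flasks, and they come down to one: of the substrate you charge, how much is still intermediate when the time is up?

| setting | zeta | epsilon | beta |
|---|---|---|---|
| substrate | 0.052 M | 0.052 M | 0.052 M |
| solid partner | 0.0546 M | 0.0546 M | 0.0546 M |
| temperature | −5 °C | −20 °C | 10 °C |
| time | 1.0 h | 1.0 h | 1.0 h |

- the flask with the highest amount of intermediate, in percent of the substrate charged ("all alike" if they lie within 1.5 percentage points) (zeta / epsilon / beta / all alike)
- final intermediate, as a percentage of the substrate charged, in zeta
- final intermediate, as a percentage of the substrate charged, in epsilon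
- final intermediate, as a percentage of the substrate charged, in beta

- percent here means substrate units held: one homo product counts as two
- where a step has two of a species, its rate is k times that concentration squared, and two are used at each turn
- solid partner is a solid; its amount is given per volume of the solution
- the constants hold at −20 °C; other temperatures follow from the activation energies and enthalpies
- at the start none of the solid partner is in solution

    fresh partner ⇌ dormant form (K1 = 1.5, k1 = 1.1 × 10⁻⁴ s⁻¹, Ea1 = 79.0 kJ mol⁻¹, ΔH1 = 12.0 kJ mol⁻¹)
    solid partner ⇌ fresh partner, rate k2*(cs2 - [fresh partner]) while solid is left; crystals form when [fresh partner] > cs2 (cs2 = 16 mM, k2 = 1.2 × 10⁻⁴ s⁻¹)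
    target ⇌ isomer of the product (K3 = 0.55, k3 = 1.6 × 10⁻⁴ s⁻¹, Ea3 = 86.0 kJ mol⁻¹, ΔH3 = −59.0 kJ mol⁻¹)
    2 intermediate → homo product (k4 = 1.6 × 10⁻⁴ M⁻¹ s⁻¹, Ea4 = 56.0 kJ mol⁻¹)
    fresh partner + intermediate → target (k5 = 0.0040 M⁻¹ s⁻¹, Ea5 = 41.0 kJ mol⁻¹)
    substrate → intermediate (k6 = 2.0 × 10⁻⁴ s⁻¹, Ea6 = 74.0 kJ mol⁻¹)
    (constants at −20 °C)

Write the balance of the substrate, because it is the smaller charge, the limiting reagent. Each unit sits as substrate, intermediate, homo product, target or isomer of the product. Substrate becomes intermediate by a first-order step of constant k, so the share converted, C, is one minus e to the power minus k times the time. Two intermediate then pair to homo product. Take the time divided by the first half-life of that pairing with the full charge standing as intermediate, which is twice the pairing constant at that temperature, times the charge, times the time. Call this the loss number q; in zeta it is 0.265. The share kept, W, is then C divided by one plus q times C. This treats intermediate as present from the start, which overcounts pairing. It also leaves out target, which undercounts loss, though dissolving can supply at most 13.3% of the substrate charge in the hour.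

My reckoning, flask by flask:

- epsilon: C 51.3%, q 0.0599, W 49.8%
- zeta: C 99.4%, q 0.265, W 78.7%
- beta: C >99.9%, q 1.00, W 49.9%

Read the rows down. In epsilon, q is small, so what you lose there is unconverted substrate, not pairing. In beta, C is full but q has climbed to about one, so the hour equals the first half-life and W is about half. Zeta sits between: C is nearly all of the charge and q is a quarter. My pick is therefore zeta.

The forecast also names zeta, with 81% there, above my figure, 49.8% in epsilon and 48% in beta, for “conversion nearly complete and only moderate homo-coupling”.

The simulation gives zeta, with 80.0% in zeta, 49.4% in epsilon and 48.1% in beta.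

In zeta, half of the substrate step's turnover was done by 0.134 h and 0.58% of the charge stood at the end, while 21% of the dissolving turnover was done by 0.200 h. At the end of the hour, zeta held 15.1% homo product, 3.86% target and 0.429% isomer of the product. In a repeat of zeta at 20 °C, where substrate stood at 0% at the end, q rises from 0.265 to 2.26. With C full, W is 30.7%, and that flask held 28.5%.

All constants were drawn at random within sensible limits; the result is computed.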